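**Plan**

- Retrosynthesis: after the ten aryl O–alkyl bonds, three aromatic C–C bonds of resorcinol ring B are cut together (C1–C6, C2–C3 and C4–C5 of ring B). This also opens the seven-membered ring and leaves a diyne plus ethoxyacetylene.
- The cut is possible because ring B is fused to the seven-membered ring and spans two methines: C8a (C3 of the dihydrobenzofuran that carries ring B) and C7b (the methine bearing the 2,4-dihydroxyphenyl group). These sit five atoms apart on the central benzene ring (C8a–C(ar)–C(ar)–CH2–C7b), so an ethynyl group on C8a and an ethoxyethynyl group on C7b are already tethered.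
- Further cuts: C7b–aryl (conjugate addition to an enoate), the butenoate arm on the central ring (allylation at a C–Br bond, then cross-metathesis), and the C2–C3 bonds of both dihydrobenzofurans (carbene C–H insertions into benzyl ethers), back to 1-bromo-3,5-dimethoxybenzene.
- Forward order: central ring with acetate arm and aroyl group, then dihydrobenzofuran 1 (contains C8a), dihydrobenzofuran 2, side chain and C7b, ynol ether and terminal alkyne, ring B together with the seven-membered ring, and last the global dealkylation.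
- Stereochemistry: each dihydrobenzofuran takes its absolute configuration from a chiral dirhodium carboxylate in the C–H insertion and its trans geometry from equilibration (base at the ester-bearing carbon, acid at the O-benzylic carbon). C7b comes from a chiral-diene rhodium conjugate addition. The key step forms no stereocentre.

Key step: step 20

Remark: the hand of each chiral ligand named in steps 8 and 15 (S-PTTL, the (R,R)-diene) is assigned by analogy with simpler substrates; if a ligand induces the opposite sense, its mirror image is used.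

**Route**

Step 1
Reactants: 1 1-bromo-3,5-dimethoxybenzene; 2 methyl chlorooxoacetate
Product: 3 methyl 2-(2-bromo-4,6-dimethoxyphenyl)-2-oxoacetate
Conditions: TiCl4, CH2Cl2, −10 °C → rt
Reagents that add atoms: none
Why: Friedel–Crafts acylation should occur at the position ortho to bromine and para to a methoxy group, because the site between the two methoxy groups is shielded, and this brings in both carbons of the later arylacetate.

Step 2
Reactants: 3 methyl 2-(2-bromo-4,6-dimethoxyphenyl)-2-oxoacetate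
Product: 4 methyl 2-(2-bromo-4,6-dimethoxyphenyl)acetate
Conditions: Et3SiH (3 equiv), CF3CO2H, 0 °C → rt
Reagents that add atoms: none
Why: Ionic hydrogenation should take the aryl keto group down to CH2 because the 2,4-dimethoxyaryl ring stabilises the benzylic cations on the way, while ester and aryl bromide are inert to silane and acid.

Step 3
Reactants: 4 methyl 2-(2-bromo-4,6-dimethoxyphenyl)acetate
Product: 5 methyl 2-(2-bromo-4,6-dihydroxyphenyl)acetate
Conditions: BBr3 (2.5 equiv), CH2Cl2, −78 → 0 °C; aq. NaHCO3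
Reagents that add atoms: none
Why: Lewis-acid ether cleavage with BBr3 should remove both aryl methyl groups at low temperature, where the methyl ester and the aryl bromide survive, and the buffered work-up avoids lactonisation.

Step 4
Reactants: 5 methyl 2-(2-bromo-4,6-dihydroxyphenyl)acetate; 6 3,5-dimethoxybenzonitrile
Product: 8 methyl 2-[2-bromo-3-(3,5-dimethoxybenzoyl)-4,6-dihydroxyphenyl]acetate, via ketiminium chloride 7 (not isolated)
Conditions: ZnCl2, HCl (g), Et2O, 0 °C → rt; then H2O, 50 °C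
Reagents that add atoms: water, O
Why: Hoesch acylation should attack the only free ring position that is para to one hydroxyl and ortho to the other (the site between the two hydroxyls is the less reactive one in this reaction class), and hydrolysis of ketiminium salt 7 then gives the ortho-hydroxy diaryl ketone.

Step 5
Reactants: 8 methyl 2-[2-bromo-3-(3,5-dimethoxybenzoyl)-4,6-dihydroxyphenyl]acetate; 9 4-methoxybenzyl chloride
Product: 10 methyl 2-{2-bromo-3-(3,5-dimethoxybenzoyl)-4-hydroxy-6-[(4-methoxyphenyl)methoxy]phenyl}acetate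
Conditions: K2CO3 (1.1 equiv), acetone, 50 °C
Reagents that add atoms: none
Why: Williamson etherification should be selective because the hydroxyl ortho to the ketone is tied up in a hydrogen bond, so one equivalent of 9 alkylates only the free hydroxyl para to the carbonyl, which is the oxygen next to the acetate arm.

Step 6
Reactants: 10 the mono-ether from step 5; 11 (2,4-dimethoxyphenyl)methanol
Product: 12 methyl 2-{2-bromo-3-(3,5-dimethoxybenzoyl)-4-[(2,4-dimethoxyphenyl)methoxy]-6-[(4-methoxyphenyl)methoxy]phenyl}acetate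
Conditions: PPh3, diisopropyl azodicarboxylate, THF, 0 °C → rt
Reagents that add atoms: none
Why: Mitsunobu etherification should alkylate the remaining chelated but acidic phenol under neutral conditions, which spares the arylacetate and avoids the unstable 2,4-dimethoxybenzyl halides.

Step 7
Reactants: 12 the bis-benzyl ether from step 6
Product: 13 methyl 2-diazo-2-aryl-acetate of 12 (N2 on the former CH2 of the acetate arm)
Conditions: 4-acetamidobenzenesulfonyl azide, DBU, MeCN, 0 °C → rt
Reagents that add atoms: 4-acetamidobenzenesulfonyl azide, CC(=O)Nc1ccc(cc1)S(=O)(=O)N=[N+]=[N-]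
Why: Regitz diazo transfer to the DBU-generated arylacetate anion should give the aryl diazoacetate, the diaryl ketone being non-enolisable and inert.

Step 8
Reactants: 13 the aryl diazoacetate
Product: 15 methyl (2R,3R)-4-bromo-5-(3,5-dimethoxybenzoyl)-6-[(2,4-dimethoxyphenyl)methoxy]-2-(4-methoxyphenyl)-2,3-dihydro-1-benzofuran-3-carboxylate (2,3-trans), via cis ester 14 (not isolated)
Conditions: Rh2(S-PTTL)4 [dirhodium tetrakis(N-phthaloyl-(S)-tert-leucinate), 1 mol%], toluene, −60 °C; then NaOMe, MeOH, rt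
Reagents that add atoms: none
Why: Intramolecular 1,5-C–H insertion of the donor/acceptor rhodium carbene into the neighbouring O–CH2–aryl bond should close the dihydrobenzofuran with the chiral carboxylate ligands setting C2 (R) in cis ester 14, and methoxide then epimerises the ester-bearing C3 to the more stable trans isomer (3R).

Step 9
Reactants: 15 the trans keto ester
Product: 17 hydrazone of 15 (C=N–NH2 in place of the ketone C=O, 2R,3R), via N-silyl hydrazone 16 (not isolated)
Conditions: 1,2-bis(tert-butyldimethylsilyl)hydrazine, Sc(OTf)3 (1 mol%), CHCl3, 60 °C; then Bu4NF, THF, 0 °C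
Reagents that add atoms: 1,2-bis(tert-butyldimethylsilyl)hydrazine, CC(C)(C)[Si](C)(C)NN[Si](C)(C)C(C)(C)C
Why: Lewis-acid-catalysed condensation with the bis-silyl hydrazine should convert the hindered diaryl ketone into hydrazone 16 without touching the methyl ester (which free hydrazine would attack), and fluoride then removes the N-silyl group.

Step 10
Reactants: 17 the hydrazone
Product: 20 methyl (2R,3R,5S,6S)-4-bromo-6-(2,4-dimethoxyphenyl)-5-(3,5-dimethoxyphenyl)-2-(4-methoxyphenyl)-2,3,5,6-tetrahydrobenzo[1,2-b:5,4-b']difuran-3-carboxylate, via diaryldiazomethane 18 (not isolated), via 5,6-cis isomer 19 (not isolated)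
Conditions: MnO2, CH2Cl2, rt, filtration; Rh2(PTAD)4 [dirhodium tetrakis(1-adamantyl(phthalimido)acetate), 1 mol%, using the enantiomer that gives the (5S) product], CH2Cl2, 0 °C; then CF3CO2H, 0 °C, brief
Reagents that add atoms: none
Why: MnO2 dehydrogenates the hydrazone to diazo compound 18, whose donor/donor rhodium carbene should undergo 1,5-C–H insertion into the adjacent O–CH2–aryl bond with the chiral catalyst setting C5 (S), and acid then equilibrates C6 through the 2,4-dimethoxybenzylic cation so that the expected kinetic cis isomer 19 ends as the trans compound (6S).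

Step 11
Reactants: 20 the bis-dihydrobenzofuran methyl ester
Product: 21 [(2R,3S,5S,6S)-4-bromo-6-(2,4-dimethoxyphenyl)-5-(3,5-dimethoxyphenyl)-2-(4-methoxyphenyl)-2,3,5,6-tetrahydrobenzo[1,2-b:5,4-b']difuran-3-yl]methanol
Conditions: LiBH4, THF/MeOH, 0 °C → rt
Reagents that add atoms: none
Why: Borohydride reduction of the ester to the primary alcohol should leave the aryl bromide and both benzylic ethers alone and does not touch C3 (the descriptor changes only by priority).

Step 12
Reactants: 21 the primary alcohol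
Product: 22 tert-butyldimethylsilyl ether of 21 (2R,3S,5S,6S)
Conditions: t-BuMe2SiCl, imidazole, DMF, rt
Reagents that add atoms: tert-butyldimethylsilyl chloride, CC(C)(C)[Si](C)(C)Cl
Why: Silylation masks the alcohol through the organometallic and strongly basic steps that follow and can later be undone with fluoride, which an ynol ether tolerates.

Step 13
Reactants: 22 the aryl bromide; 23 2-allyl-4,4,5,5-tetramethyl-1,3,2-dioxaborolane
Product: 24 4-allyl analogue of 22 (allyl in place of Br, 2R,3S,5S,6S)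
Conditions: Pd(OAc)2, SPhos, K3PO4, toluene/H2O, 90 °C
Reagents that add atoms: none
Why: Suzuki–Miyaura allylation should work because the bulky electron-rich biarylphosphine lets zerovalent palladium insert into the doubly ortho-substituted C–Br bond, after which the allyl group transfers from boron.

Step 14
Reactants: 24 the allylarene; 25 ethyl acrylate
Product: 26 ethyl (2E)-4-arylbut-2-enoate of the bis-dihydrobenzofuran core (CH2–CH=CH–CO2Et in place of allyl)
Conditions: second-generation Hoveyda–Grubbs catalyst (5 mol%), 25 (5 equiv), CH2Cl2, 40 °C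
Reagents that add atoms: none
Why: Olefin cross-metathesis between a terminal allylarene and the electron-poor acrylate should give the (E)-enoate selectively with loss of ethene.

Step 15
Reactants: 26 the (E)-enoate; 27 (2,4-dimethoxyphenyl)boronic acid
Product: 28 ethyl (3S)-3-(2,4-dimethoxyphenyl)-4-arylbutanoate of the core (new stereocentre C7b)
Conditions: [RhCl(C2H4)2]2 (2.5 mol%), (1R,4R)-2,5-diphenylbicyclo[2.2.2]octa-2,5-diene (5.5 mol%), 27 (3 equiv), KOH (0.5 equiv), dioxane/H2O 10:1, 40 °C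
Reagents that add atoms: none
Why: In this Hayashi–Miyaura 1,4-addition the aryl–rhodium species held by the C2-symmetric diene adds to one face of the (E)-enoate and water protonates the oxa-π-allyl intermediate, so the ligand and not the remote ring stereocentres should set C7b.

Step 16
Reactants: 28 the β-aryl ethyl ester
Product: 30 ethyl ynol ether with a (2S)-2-(2,4-dimethoxyphenyl)-4-ethoxybut-3-yn-1-yl side chain on the core, via ketene acetal phosphate 29 (not isolated)
Conditions: LiN(i-Pr)2 (1.1 equiv), THF, −78 °C; ClP(O)(OEt)2; then t-BuLi (2.2 equiv), −78 °C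
Reagents that add atoms: none
Why: Enolisation and O-phosphorylation give ketene acetal phosphate 29, from which tert-butyllithium removes the vinylic proton and expels diethyl phosphate (β-elimination of an ester enol phosphate to a 1-alkoxyalkyne) at a temperature where the benzylic C–H at C7b should stay intact.

Step 17
Reactants: 30 the silyl-protected ynol ether
Product: 31 primary alcohol of 30 (CH2OH on C3 of the core)
Conditions: Bu4NF, THF, 0 °C
Reagents that add atoms: none
Why: Fluoride cleaves the Si–O bond in a basic medium, which is chosen because the ynol ether hydrates under acid but is inert to fluoride.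

Step 18
Reactants: 31 the alcohol
Product: 32 aldehyde of 31 (CHO on C3 of the core, 3R)
Conditions: Dess–Martin periodinane, pyridine, CH2Cl2, 0 °C
Reagents that add atoms: none
Why: Buffered Dess–Martin oxidation should give the aldehyde without free acid that would hydrate the ynol ether, and the epimerisable C3 stays in its thermodynamic trans arrangement.

Step 19
Reactants: 32 the aldehyde
Product: 33 (2R,3R,5S,6S)-4-[(2S)-2-(2,4-dimethoxyphenyl)-4-ethoxybut-3-yn-1-yl]-6-(2,4-dimethoxyphenyl)-5-(3,5-dimethoxyphenyl)-3-ethynyl-2-(4-methoxyphenyl)-2,3,5,6-tetrahydrobenzo[1,2-b:5,4-b']difuran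
Conditions: dimethyl (1-diazo-2-oxopropyl)phosphonate, K2CO3, MeOH, 0 °C → rt
Reagents that add atoms: dimethyl (1-diazo-2-oxopropyl)phosphonate, CC(=O)C(=[N+]=[N-])P(=O)(OC)OC
Why: In the Ohira–Bestmann homologation the diazomethylphosphonate anion adds to the aldehyde and the resulting alkylidene carbene rearranges to the terminal alkyne, any enolisation at C8a returns to the trans isomer fixed by C2, and the ynol ether is stable to methanolic carbonate.

Step 20
Reactants: 33 the diyne; 34 ethoxyacetylene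
Product: 35 octa-O-methyl di-O-ethyl ether of the target (ethyl on both ring-B oxygens, all five stereocentres as in 36)
Conditions: Cp*RuCl(cod) (10 mol%), 34 (5 equiv), ClCH2CH2Cl, rt, slow addition of 33
Reagents that add atoms: none
Why: After loss of cyclooctadiene the ruthenium centre couples the two tethered alkynes of 33 oxidatively through their internal carbons to a ruthenacyclopentadiene, 34 inserts, and reductive elimination releases the arene; the closest known reaction type is the ruthenium-catalysed (2+2+2) cyclotrimerisation of an α,ω-diyne with a terminal alkyne, including cases that build benzo-fused seven-membered rings. The seven-membered ring closes in the oxidative coupling, as the carbocycle fused to the metallacycle, and benzene ring B closes in the insertion and reductive-elimination sequence. No stereocentre is formed, and the neutral room-temperature conditions leave the propargylic centres C8a and C7b unchanged. The step needs cross- over homo-trimerisation, which slow addition of 33 into excess 34 should secure, and a 1,3-relationship of the two ethoxy groups, which follows because the ethoxy-bearing α-carbon of the metallacycle is the hindered one, so the substituted carbon of 34 bonds to the unsubstituted terminus. The five-atom tether is pre-organised because two of its atoms are adjacent carbons of the central benzene ring.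

Step 21
Reactants: 35 the decaalkyl ether
Product: 36 CNP0283541.1 (target)
Conditions: BBr3 (15 equiv), CH2Cl2, −78 → 0 °C; MeOH quench
Reagents that add atoms: none
Why: BBr3 ether cleavage should remove all eight methyl and both ethyl groups by bromide attack on the O-alkyl carbons, and since both dihydrobenzofurans are already the thermodynamic trans isomers, reversible opening at the benzylic C–O bonds does not change the configuration.

**Compound list**

1 | 1-bromo-3,5-dimethoxybenzene | COc1cc(Br)cc(OC)c1 | starting material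
2 | methyl chlorooxoacetate | COC(=O)C(=O)Cl | starting material
3 | methyl 2-(2-bromo-4,6-dimethoxyphenyl)-2-oxoacetate | COC(=O)C(=O)c1c(Br)cc(OC)cc1OC | intermediate
4 | methyl 2-(2-bromo-4,6-dimethoxyphenyl)acetate | COC(=O)Cc1c(Br)cc(OC)cc1OC | intermediate
5 | methyl 2-(2-bromo-4,6-dihydroxyphenyl)acetate | COC(=O)Cc1c(Br)cc(O)cc1O | intermediate
6 | 3,5-dimethoxybenzonitrile | COc1cc(cc(OC)c1)C#N | starting material
7 | [2-bromo-4,6-dihydroxy-3-(2-methoxy-2-oxoethyl)phenyl](3,5-dimethoxyphenyl)methaniminium chloride | COC(=O)Cc1c(Br)c(C(=[NH2+])c2cc(OC)cc(OC)c2)c(O)cc1O.[Cl-] | intermediate (not isolated)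
8 | methyl 2-[2-bromo-3-(3,5-dimethoxybenzoyl)-4,6-dihydroxyphenyl]acetate | COC(=O)Cc1c(Br)c(C(=O)c2cc(OC)cc(OC)c2)c(O)cc1O | intermediate
9 | 4-methoxybenzyl chloride | COc1ccc(CCl)cc1 | starting material
10 | methyl 2-{2-bromo-3-(3,5-dimethoxybenzoyl)-4-hydroxy-6-[(4-methoxyphenyl)methoxy]phenyl}acetate | COC(=O)Cc1c(Br)c(C(=O)c2cc(OC)cc(OC)c2)c(O)cc1OCc1ccc(OC)cc1 | intermediate
11 | (2,4-dimethoxyphenyl)methanol | COc1ccc(CO)c(OC)c1 | starting material
12 | methyl 2-{2-bromo-3-(3,5-dimethoxybenzoyl)-4-[(2,4-dimethoxyphenyl)methoxy]-6-[(4-methoxyphenyl)methoxy]phenyl}acetate | COC(=O)Cc1c(Br)c(C(=O)c2cc(OC)cc(OC)c2)c(OCc2ccc(OC)cc2OC)cc1OCc1ccc(OC)cc1 | intermediate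
13 | methyl 2-{2-bromo-3-(3,5-dimethoxybenzoyl)-4-[(2,4-dimethoxyphenyl)methoxy]-6-[(4-methoxyphenyl)methoxy]phenyl}-2-diazoacetate | COC(=O)C(=[N+]=[N-])c1c(Br)c(C(=O)c2cc(OC)cc(OC)c2)c(OCc2ccc(OC)cc2OC)cc1OCc1ccc(OC)cc1 | intermediate
14 | methyl (2R,3S)-4-bromo-5-(3,5-dimethoxybenzoyl)-6-[(2,4-dimethoxyphenyl)methoxy]-2-(4-methoxyphenyl)-2,3-dihydro-1-benzofuran-3-carboxylate (2,3-cis) | COc1ccc([C@@H]2Oc3cc(OCc4ccc(OC)cc4OC)c(C(=O)c4cc(OC)cc(OC)c4)c(Br)c3[C@@H]2C(=O)OC)cc1 | intermediate (not isolated)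
15 | methyl (2R,3R)-4-bromo-5-(3,5-dimethoxybenzoyl)-6-[(2,4-dimethoxyphenyl)methoxy]-2-(4-methoxyphenyl)-2,3-dihydro-1-benzofuran-3-carboxylate (2,3-trans) | COc1ccc([C@@H]2Oc3cc(OCc4ccc(OC)cc4OC)c(C(=O)c4cc(OC)cc(OC)c4)c(Br)c3[C@H]2C(=O)OC)cc1 | intermediate
16 | methyl (2R,3R)-4-bromo-5-[{2-[tert-butyl(dimethyl)silyl]hydrazinylidene}(3,5-dimethoxyphenyl)methyl]-6-[(2,4-dimethoxyphenyl)methoxy]-2-(4-methoxyphenyl)-2,3-dihydro-1-benzofuran-3-carboxylate | COc1ccc([C@@H]2Oc3cc(OCc4ccc(OC)cc4OC)c(C(=NN[Si](C)(C)C(C)(C)C)c4cc(OC)cc(OC)c4)c(Br)c3[C@H]2C(=O)OC)cc1 | intermediate (not isolated)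
17 | methyl (2R,3R)-4-bromo-5-[(3,5-dimethoxyphenyl)(hydrazinylidene)methyl]-6-[(2,4-dimethoxyphenyl)methoxy]-2-(4-methoxyphenyl)-2,3-dihydro-1-benzofuran-3-carboxylate | COc1ccc([C@@H]2Oc3cc(OCc4ccc(OC)cc4OC)c(C(=NN)c4cc(OC)cc(OC)c4)c(Br)c3[C@H]2C(=O)OC)cc1 | intermediate
18 | methyl (2R,3R)-4-bromo-5-[diazo(3,5-dimethoxyphenyl)methyl]-6-[(2,4-dimethoxyphenyl)methoxy]-2-(4-methoxyphenyl)-2,3-dihydro-1-benzofuran-3-carboxylate | COc1ccc([C@@H]2Oc3cc(OCc4ccc(OC)cc4OC)c(C(=[N+]=[N-])c4cc(OC)cc(OC)c4)c(Br)c3[C@H]2C(=O)OC)cc1 | intermediate (not isolated)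
19 | methyl (2R,3R,5S,6R)-4-bromo-6-(2,4-dimethoxyphenyl)-5-(3,5-dimethoxyphenyl)-2-(4-methoxyphenyl)-2,3,5,6-tetrahydrobenzo[1,2-b:5,4-b']difuran-3-carboxylate (5,6-cis) | COc1ccc([C@@H]2Oc3cc4c(c(Br)c3[C@H]2C(=O)OC)[C@H](c2cc(OC)cc(OC)c2)[C@H](c2ccc(OC)cc2OC)O4)cc1 | intermediate (not isolated)
20 | methyl (2R,3R,5S,6S)-4-bromo-6-(2,4-dimethoxyphenyl)-5-(3,5-dimethoxyphenyl)-2-(4-methoxyphenyl)-2,3,5,6-tetrahydrobenzo[1,2-b:5,4-b']difuran-3-carboxylate | COc1ccc([C@@H]2Oc3cc4c(c(Br)c3[C@H]2C(=O)OC)[C@H](c2cc(OC)cc(OC)c2)[C@@H](c2ccc(OC)cc2OC)O4)cc1 | intermediate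
21 | [(2R,3S,5S,6S)-4-bromo-6-(2,4-dimethoxyphenyl)-5-(3,5-dimethoxyphenyl)-2-(4-methoxyphenyl)-2,3,5,6-tetrahydrobenzo[1,2-b:5,4-b']difuran-3-yl]methanol | COc1ccc([C@@H]2Oc3cc4c(c(Br)c3[C@H]2CO)[C@H](c2cc(OC)cc(OC)c2)[C@@H](c2ccc(OC)cc2OC)O4)cc1 | intermediate
22 | {[(2R,3S,5S,6S)-4-bromo-6-(2,4-dimethoxyphenyl)-5-(3,5-dimethoxyphenyl)-2-(4-methoxyphenyl)-2,3,5,6-tetrahydrobenzo[1,2-b:5,4-b']difuran-3-yl]methoxy}(tert-butyl)dimethylsilane | COc1ccc([C@@H]2Oc3cc4c(c(Br)c3[C@H]2CO[Si](C)(C)C(C)(C)C)[C@H](c2cc(OC)cc(OC)c2)[C@@H](c2ccc(OC)cc2OC)O4)cc1 | intermediate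
23 | 2-allyl-4,4,5,5-tetramethyl-1,3,2-dioxaborolane | C=CCB1OC(C)(C)C(C)(C)O1 | starting material
24 | tert-butyl{[(2R,3S,5S,6S)-6-(2,4-dimethoxyphenyl)-5-(3,5-dimethoxyphenyl)-2-(4-methoxyphenyl)-4-(prop-2-en-1-yl)-2,3,5,6-tetrahydrobenzo[1,2-b:5,4-b']difuran-3-yl]methoxy}dimethylsilane | COc1ccc([C@@H]2Oc3cc4c(c(CC=C)c3[C@H]2CO[Si](C)(C)C(C)(C)C)[C@H](c2cc(OC)cc(OC)c2)[C@@H](c2ccc(OC)cc2OC)O4)cc1 | intermediate
25 | ethyl acrylate | C=CC(=O)OCC | starting material
26 | ethyl (2E)-4-[(2R,3S,5S,6S)-3-({[tert-butyl(dimethyl)silyl]oxy}methyl)-6-(2,4-dimethoxyphenyl)-5-(3,5-dimethoxyphenyl)-2-(4-methoxyphenyl)-2,3,5,6-tetrahydrobenzo[1,2-b:5,4-b']difuran-4-yl]but-2-enoate | COc1ccc([C@@H]2Oc3cc4c(c(C/C=C/C(=O)OCC)c3[C@H]2CO[Si](C)(C)C(C)(C)C)[C@H](c2cc(OC)cc(OC)c2)[C@@H](c2ccc(OC)cc2OC)O4)cc1 | intermediate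
27 | (2,4-dimethoxyphenyl)boronic acid | COc1ccc(B(O)O)c(OC)c1 | starting material
28 | ethyl (3S)-4-[(2R,3S,5S,6S)-3-({[tert-butyl(dimethyl)silyl]oxy}methyl)-6-(2,4-dimethoxyphenyl)-5-(3,5-dimethoxyphenyl)-2-(4-methoxyphenyl)-2,3,5,6-tetrahydrobenzo[1,2-b:5,4-b']difuran-4-yl]-3-(2,4-dimethoxyphenyl)butanoate | COc1ccc([C@@H]2Oc3cc4c(c(C[C@@H](CC(=O)OCC)c5ccc(OC)cc5OC)c3[C@H]2CO[Si](C)(C)C(C)(C)C)[C@H](c2cc(OC)cc(OC)c2)[C@@H](c2ccc(OC)cc2OC)O4)cc1 | intermediate
29 | (1E,3S)-4-[(2R,3S,5S,6S)-3-({[tert-butyl(dimethyl)silyl]oxy}methyl)-6-(2,4-dimethoxyphenyl)-5-(3,5-dimethoxyphenyl)-2-(4-methoxyphenyl)-2,3,5,6-tetrahydrobenzo[1,2-b:5,4-b']difuran-4-yl]-3-(2,4-dimethoxyphenyl)-1-ethoxybut-1-en-1-yl diethyl phosphate | COc1ccc([C@@H]2Oc3cc4c(c(C[C@@H](/C=C(\OCC)OP(=O)(OCC)OCC)c5ccc(OC)cc5OC)c3[C@H]2CO[Si](C)(C)C(C)(C)C)[C@H](c2cc(OC)cc(OC)c2)[C@@H](c2ccc(OC)cc2OC)O4)cc1 | intermediate (not isolated)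
30 | tert-butyl{[(2R,3S,5S,6S)-4-[(2S)-2-(2,4-dimethoxyphenyl)-4-ethoxybut-3-yn-1-yl]-6-(2,4-dimethoxyphenyl)-5-(3,5-dimethoxyphenyl)-2-(4-methoxyphenyl)-2,3,5,6-tetrahydrobenzo[1,2-b:5,4-b']difuran-3-yl]methoxy}dimethylsilane | COc1ccc([C@@H]2Oc3cc4c(c(C[C@@H](C#COCC)c5ccc(OC)cc5OC)c3[C@H]2CO[Si](C)(C)C(C)(C)C)[C@H](c2cc(OC)cc(OC)c2)[C@@H](c2ccc(OC)cc2OC)O4)cc1 | intermediate
31 | [(2R,3S,5S,6S)-4-[(2S)-2-(2,4-dimethoxyphenyl)-4-ethoxybut-3-yn-1-yl]-6-(2,4-dimethoxyphenyl)-5-(3,5-dimethoxyphenyl)-2-(4-methoxyphenyl)-2,3,5,6-tetrahydrobenzo[1,2-b:5,4-b']difuran-3-yl]methanol | COc1ccc([C@@H]2Oc3cc4c(c(C[C@@H](C#COCC)c5ccc(OC)cc5OC)c3[C@H]2CO)[C@H](c2cc(OC)cc(OC)c2)[C@@H](c2ccc(OC)cc2OC)O4)cc1 | intermediate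
32 | (2R,3R,5S,6S)-4-[(2S)-2-(2,4-dimethoxyphenyl)-4-ethoxybut-3-yn-1-yl]-6-(2,4-dimethoxyphenyl)-5-(3,5-dimethoxyphenyl)-2-(4-methoxyphenyl)-2,3,5,6-tetrahydrobenzo[1,2-b:5,4-b']difuran-3-carbaldehyde | COc1ccc([C@@H]2Oc3cc4c(c(C[C@@H](C#COCC)c5ccc(OC)cc5OC)c3[C@H]2C=O)[C@H](c2cc(OC)cc(OC)c2)[C@@H](c2ccc(OC)cc2OC)O4)cc1 | intermediate
33 | (2R,3R,5S,6S)-4-[(2S)-2-(2,4-dimethoxyphenyl)-4-ethoxybut-3-yn-1-yl]-6-(2,4-dimethoxyphenyl)-5-(3,5-dimethoxyphenyl)-3-ethynyl-2-(4-methoxyphenyl)-2,3,5,6-tetrahydrobenzo[1,2-b:5,4-b']difuran | COc1ccc([C@@H]2Oc3cc4c(c(C[C@@H](C#COCC)c5ccc(OC)cc5OC)c3[C@H]2C#C)[C@H](c2cc(OC)cc(OC)c2)[C@@H](c2ccc(OC)cc2OC)O4)cc1 | intermediate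
34 | ethoxyacetylene (ethoxyethyne) | C#COCC | starting material
35 | octa-O-methyl di-O-ethyl ether of 36 (ethoxy on both ring-B oxygens, methoxy on the other eight; stereocentres as in 36) | COc1ccc([C@@H]2Oc3cc4c(c5c3[C@H]2c2cc(OCC)cc(OCC)c2[C@@H](c2ccc(OC)cc2OC)C5)[C@H](c2cc(OC)cc(OC)c2)[C@@H](c2ccc(OC)cc2OC)O4)cc1 | intermediate
36 | CNP0283541.1 | Oc1ccc([C@@H]2Oc3cc4c(c5c3[C@H]2c2cc(O)cc(O)c2[C@@H](c2ccc(O)cc2O)C5)[C@H](c2cc(O)cc(O)c2)[C@@H](c2ccc(O)cc2O)O4)cc1 | target

**Counts and risks**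

Total step count: 21. Longest linear sequence: 21 steps (from 1).

Steps most likely to fail:

Step 20. Ethoxyacetylene may cyclotrimerise with itself, the ruthenacycle from 33 may capture a second molecule of 33 instead of 34, or insertion may leak towards the 1,2-dialkoxy isomer. The fallback sets out from 33 and changes the source of the second ring-B oxygen from an alkynyl ether to boron. Under the same Cp*RuCl(cod) catalysis, 33 is combined with 2-ethynyl-4,4,5,5-tetramethyl-1,3,2-dioxaborolane, a partner that does not self-trimerise readily and whose bulky boryl carbon should bond to the unsubstituted diyne terminus; this gives the ring-B pinacol arylboronate F1. NaBO3·4H2O in THF/H2O oxidises the C–B bond to the ring-B monophenol F2. EtI and K2CO3 in DMF ethylate the phenol, and the route is rejoined at 35.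

Step 16. tert-Butyllithium may attack phosphorus of 29 and regenerate the enolate, or remove the benzylic, allylic proton at C7b and erode its configuration. The fallback sets out from 28 and builds the ynol ether by the classical enol-ether bromination and double dehydrobromination. Reductive acetylation (i-Bu2AlH, −78 °C; then Ac2O, pyridine, DMAP) gives the α-acetoxy ethyl ether F3. Me3SiOTf with i-Pr2NEt eliminates acetic acid to the ethyl enol ether F4. Bromine (1 equiv, CH2Cl2, −78 °C) adds across the enol ether faster than it attacks the arenes and gives the 1,2-dibromo ether F5. DBU removes HBr to the 2-bromo enol ether F6. LiN(i-Pr)2 at −78 °C effects the second dehydrobromination, and the route is rejoined at 30.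

Step 9. The condensation may stall at a ketone flanked by bromine and a benzyloxy group, or the Lewis acid may begin to cleave the 2,4-dimethoxybenzyl ether. The fallback sets out from 15 and activates the carbonyl as a thiocarbonyl. Lawesson's reagent (toluene, 80 °C) converts the diaryl ketone into the diaryl thioketone F7, which should react faster than the ester. Hydrazine hydrate (THF, 0 °C) then adds to the C=S carbon far faster than to the ester and expels H2S, and the route is rejoined at 17.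

**Further compounds**

F1 | step 20 | analogue of 35 with a 4,4,5,5-tetramethyl-1,3,2-dioxaborolan-2-yl group on ring B in place of the ethoxy group that comes from 34 (stereocentres as in 35) | COc1ccc([C@@H]2Oc3cc4c(c5c3[C@H]2c2cc(B3OC(C)(C)C(C)(C)O3)cc(OCC)c2[C@@H](c2ccc(OC)cc2OC)C5)[C@H](c2cc(OC)cc(OC)c2)[C@@H](c2ccc(OC)cc2OC)O4)cc1
F2 | step 20 | ring-B monophenol: analogue of 35 with OH in place of the ethoxy group that comes from 34 | COc1ccc([C@@H]2Oc3cc4c(c5c3[C@H]2c2cc(O)cc(OCC)c2[C@@H](c2ccc(OC)cc2OC)C5)[C@H](c2cc(OC)cc(OC)c2)[C@@H](c2ccc(OC)cc2OC)O4)cc1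
F3 | step 16 | α-acetoxy ethyl ether from 28: CH2–CH(OEt)OAc in place of CH2–CO2Et (epimers at the acetal carbon, other stereocentres as in 28) | COc1ccc([C@@H]2Oc3cc4c(c(C[C@@H](CC(OCC)OC(C)=O)c5ccc(OC)cc5OC)c3[C@H]2CO[Si](C)(C)C(C)(C)C)[C@H](c2cc(OC)cc(OC)c2)[C@@H](c2ccc(OC)cc2OC)O4)cc1
F4 | step 16 | ethyl enol ether: CH=CH–OEt in place of CH2–CO2Et of 28 (E/Z mixture) | COc1ccc([C@@H]2Oc3cc4c(c(C[C@@H](C=COCC)c5ccc(OC)cc5OC)c3[C@H]2CO[Si](C)(C)C(C)(C)C)[C@H](c2cc(OC)cc(OC)c2)[C@@H](c2ccc(OC)cc2OC)O4)cc1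
F5 | step 16 | 1,2-dibromo ether: CHBr–CHBr–OEt in place of CH=CH–OEt of F4 (diastereomer mixture) | COc1ccc([C@@H]2Oc3cc4c(c(C[C@@H](C(Br)C(Br)OCC)c5ccc(OC)cc5OC)c3[C@H]2CO[Si](C)(C)C(C)(C)C)[C@H](c2cc(OC)cc(OC)c2)[C@@H](c2ccc(OC)cc2OC)O4)cc1
F6 | step 16 | 2-bromo enol ether: CBr=CH–OEt in place of CH=CH–OEt of F4 | COc1ccc([C@@H]2Oc3cc4c(c(C[C@@H](C(Br)=COCC)c5ccc(OC)cc5OC)c3[C@H]2CO[Si](C)(C)C(C)(C)C)[C@H](c2cc(OC)cc(OC)c2)[C@@H](c2ccc(OC)cc2OC)O4)cc1
F7 | step 9 | methyl (2R,3R)-4-bromo-5-(3,5-dimethoxybenzenecarbothioyl)-6-[(2,4-dimethoxyphenyl)methoxy]-2-(4-methoxyphenyl)-2,3-dihydro-1-benzofuran-3-carboxylate | COc1ccc([C@@H]2Oc3cc(OCc4ccc(OC)cc4OC)c(C(=S)c4cc(OC)cc(OC)c4)c(Br)c3[C@H]2C(=O)OC)cc1
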